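**Retrosynthetic overview**
- Target (4S) ⇐ its tribenzyl ether by hydrogenolysis; benzyl marks the three free OH groups, methyl stays on the naphthalene 8‑O.
- Tetralone ring (the only ring formed, and formed last) ⇐ intramolecular Friedel–Crafts acylation of an (S)‑4,4‑diarylbutanoic acid onto the hydroquinone ring.
- Acid ⇐ γ,γ‑diaryl α‑keto acetal by Wolff–Kishner deoxygenation, acetal unmasking and Pinnick oxidation.
- C4 stereocentre ⇐ Rh/chiral‑diene 1,4‑addition of 2,5‑bis(benzyloxy)phenylboronic acid to a naphthyl enone, itself from a Claisen–Schmidt condensation.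
- Naphthalene and benzene rings are bought: 4,8‑dimethoxy‑1‑naphthaldehyde (para‑selective demethylation, then benzylation) and bromohydroquinone.

Assumption: 1, 5 and 7 are catalogue compounds (1 is otherwise one Vilsmeier formylation from 1,5‑dimethoxynaphthalene); the facial sense in step 6 is predicted from the Hayashi model, not from a precedent on this substrate pair, and the antipodal diene is the correction if the assay shows the opposite.

**Route**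

Step 1
Reactants: 1 4,8‑dimethoxynaphthalene‑1‑carbaldehyde
Product: 3 4‑hydroxy‑8‑methoxynaphthalene‑1‑carbaldehyde, via sodium 4‑formyl‑5‑methoxynaphthalen‑1‑olate 2 (not isolated)
Conditions: NaSEt (1.5 equiv), DMF, 100 °C; then 1 M HCl
Reagents that add atoms: none
Why: Thiolate SN2 O‑demethylation is selective for the 4‑OMe because only its naphtholate leaving group is conjugated (para) to the formyl group, whereas the peri 8‑OMe is not.

Step 2
Reactants: 3 4‑hydroxy‑8‑methoxynaphthalene‑1‑carbaldehyde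
Product: 4 4‑(benzyloxy)‑8‑methoxynaphthalene‑1‑carbaldehyde
Conditions: BnBr, K2CO3, DMF, rt
Reagents that add atoms: benzyl bromide BrCc1ccccc1
Why: Williamson ether synthesis on the acidic (vinylogous acid) naphthol proceeds cleanly under mild carbonate conditions.

Step 3
Reactants: 4 4‑(benzyloxy)‑8‑methoxynaphthalene‑1‑carbaldehyde; 5 1,1‑dimethoxypropan‑2‑one (pyruvaldehyde dimethyl acetal)
Product: 6 (3E)‑4‑[4‑(benzyloxy)‑8‑methoxynaphthalen‑1‑yl]‑1,1‑dimethoxybut‑3‑en‑2‑one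
Conditions: 10% aq NaOH, MeOH, rt
Reagents that add atoms: none
Why: Claisen–Schmidt aldol condensation, in which 5 enolises at its methyl group and the non‑enolisable aldehyde gives the conjugated (E)‑enone after E1cB dehydration.

Step 4
Reactants: 7 2‑bromobenzene‑1,4‑diol
Product: 8 1,4‑bis(benzyloxy)‑2‑bromobenzene
Conditions: BnBr (2.2 equiv), K2CO3, DMF, 60 °C
Reagents that add atoms: benzyl bromide BrCc1ccccc1
Why: Double Williamson etherification of the hydroquinone.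

Step 5
Reactants: 8 1,4‑bis(benzyloxy)‑2‑bromobenzene
Product: 11 [2,5‑bis(benzyloxy)phenyl]boronic acid, via aryllithium 9 (not isolated), via lithium aryl triisopropoxyborate 10 (not isolated)
Conditions: n‑BuLi, THF, −78 °C; B(OiPr)3, −78 °C → rt; 1 M HCl
Reagents that add atoms: triisopropyl borate CC(C)OB(OC(C)C)OC(C)C; water O
Why: Br–Li exchange at −78 °C outruns benzylic deprotonation, and borate trapping followed by hydrolysis gives the boronic acid.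

Step 6
Reactants: 6 (3E)‑4‑[4‑(benzyloxy)‑8‑methoxynaphthalen‑1‑yl]‑1,1‑dimethoxybut‑3‑en‑2‑one; 11 [2,5‑bis(benzyloxy)phenyl]boronic acid (2.5 equiv)
Product: 12 (4S)‑4‑[2,5‑bis(benzyloxy)phenyl]‑4‑[4‑(benzyloxy)‑8‑methoxynaphthalen‑1‑yl]‑1,1‑dimethoxybutan‑2‑one
Conditions: [RhCl(C2H4)2]2 (2.5 mol %), (S,S)‑Ph‑bod* (5.5 mol %), KOH (0.5 equiv), dioxane/H2O 10:1, 50 °C
Reagents that add atoms: none
Why: Hayashi–Miyaura Rh‑catalysed asymmetric conjugate addition, in which the aryl–Rh(diene) species carbometalates the (E)‑enone on its α‑si (= β‑si) face as dictated by the (S,S)‑diene, setting C4 as S; a plain enone avoids the 1,2‑addition seen with α‑keto esters and the acetal is inert to aqueous base.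

Step 7
Reactants: 12 (4S)‑4‑[2,5‑bis(benzyloxy)phenyl]‑4‑[4‑(benzyloxy)‑8‑methoxynaphthalen‑1‑yl]‑1,1‑dimethoxybutan‑2‑one
Product: 15 (4S)‑4‑[2,5‑bis(benzyloxy)phenyl]‑4‑[4‑(benzyloxy)‑8‑methoxynaphthalen‑1‑yl]butanal, via hydrazone 13 (not isolated), via dimethyl acetal 14 (not isolated)
Conditions: N2H4·H2O, KOH, diethylene glycol, 130 → 195 °C; then 2 M HCl, THF, rt
Reagents that add atoms: water O
Why: Wolff–Kishner (Huang‑Minlon) reduction removes the C2 carbonyl under base that leaves the acetal, the ethers and the non‑acidic diarylmethine centre alone (any enol ether from Kishner–Leonard elimination gives the same aldehyde), and dilute acid then unmasks the aldehyde.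

Step 8
Reactants: 15 (4S)‑4‑[2,5‑bis(benzyloxy)phenyl]‑4‑[4‑(benzyloxy)‑8‑methoxynaphthalen‑1‑yl]butanal
Product: 16 (4S)‑4‑[2,5‑bis(benzyloxy)phenyl]‑4‑[4‑(benzyloxy)‑8‑methoxynaphthalen‑1‑yl]butanoic acid
Conditions: NaClO2, NaH2PO4, 2‑methyl‑2‑butene (excess), t‑BuOH/H2O, rt
Reagents that add atoms: sodium chlorite [Na+].[O-]Cl=O
Why: Pinnick oxidation converts the aldehyde to the acid while the alkene scavenges HOCl, so the electron‑rich arenes are not chlorinated.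

Step 9
Reactants: 16 (4S)‑4‑[2,5‑bis(benzyloxy)phenyl]‑4‑[4‑(benzyloxy)‑8‑methoxynaphthalen‑1‑yl]butanoic acid
Product: 18 (4S)‑5,8‑bis(benzyloxy)‑4‑[4‑(benzyloxy)‑8‑methoxynaphthalen‑1‑yl]‑3,4‑dihydronaphthalen‑1(2H)‑one, via mixed trifluoroacetic anhydride 17 (not isolated)
Conditions: (CF3CO)2O, CH2Cl2, 0 °C → rt
Reagents that add atoms: none
Why: Intramolecular Friedel–Crafts acylation closes the six‑membered ring ortho to a benzyloxy group of the hydroquinone ring, the only strongly activated position within reach (naphthalene C2 is meta to its ether, the peri position is blocked), and the stereocentre is not involved.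

Step 10
Reactants: 18 (4S)‑5,8‑bis(benzyloxy)‑4‑[4‑(benzyloxy)‑8‑methoxynaphthalen‑1‑yl]‑3,4‑dihydronaphthalen‑1(2H)‑one
Product: 19 (4S)‑5,8‑dihydroxy‑4‑(4‑hydroxy‑8‑methoxynaphthalen‑1‑yl)‑3,4‑dihydronaphthalen‑1(2H)‑one
Conditions: H2 (1 atm), 10% Pd/C, EtOAc/MeOH, rt, stopped after 3 equiv H2
Reagents that add atoms: none
Why: Catalytic hydrogenolysis cleaves the three benzyl aryl ethers and leaves the methyl ether, the hydrogen‑bonded aryl ketone and the C4 stereocentre untouched.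

**Compound list**
1 | 4,8‑dimethoxynaphthalene‑1‑carbaldehyde | COc1cccc2c(OC)ccc(C=O)c12 | starting material
2 | sodium 4‑formyl‑5‑methoxynaphthalen‑1‑olate | COc1cccc2c([O-])ccc(C=O)c12.[Na+] | intermediate (not isolated)
3 | 4‑hydroxy‑8‑methoxynaphthalene‑1‑carbaldehyde | COc1cccc2c(O)ccc(C=O)c12 | intermediate
4 | 4‑(benzyloxy)‑8‑methoxynaphthalene‑1‑carbaldehyde | COc1cccc2c(OCc3ccccc3)ccc(C=O)c12 | intermediate
5 | 1,1‑dimethoxypropan‑2‑one | CC(=O)C(OC)OC | starting material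
6 | (3E)‑4‑[4‑(benzyloxy)‑8‑methoxynaphthalen‑1‑yl]‑1,1‑dimethoxybut‑3‑en‑2‑one | COc1cccc2c(OCc3ccccc3)ccc(/C=C/C(=O)C(OC)OC)c12 | intermediate
7 | 2‑bromobenzene‑1,4‑diol | Oc1ccc(O)c(Br)c1 | starting material
8 | 1,4‑bis(benzyloxy)‑2‑bromobenzene | Brc1cc(OCc2ccccc2)ccc1OCc1ccccc1 | intermediate
9 | [2,5‑bis(benzyloxy)phenyl]lithium | [Li]c1cc(OCc2ccccc2)ccc1OCc1ccccc1 | intermediate (not isolated)
10 | lithium [2,5‑bis(benzyloxy)phenyl]tri(propan‑2‑yloxy)borate | CC(C)O[B-](OC(C)C)(OC(C)C)c1cc(OCc2ccccc2)ccc1OCc1ccccc1.[Li+] | intermediate (not isolated)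
11 | [2,5‑bis(benzyloxy)phenyl]boronic acid | OB(O)c1cc(OCc2ccccc2)ccc1OCc1ccccc1 | intermediate
12 | (4S)‑4‑[2,5‑bis(benzyloxy)phenyl]‑4‑[4‑(benzyloxy)‑8‑methoxynaphthalen‑1‑yl]‑1,1‑dimethoxybutan‑2‑one | COc1cccc2c(OCc3ccccc3)ccc([C@@H](c3cc(OCc4ccccc4)ccc3OCc3ccccc3)CC(=O)C(OC)OC)c12 | intermediate
13 | hydrazone of 12 | COc1cccc2c(OCc3ccccc3)ccc([C@@H](c3cc(OCc4ccccc4)ccc3OCc3ccccc3)CC(=NN)C(OC)OC)c12 | intermediate (not isolated)
14 | (4S)‑4‑[2,5‑bis(benzyloxy)phenyl]‑4‑[4‑(benzyloxy)‑8‑methoxynaphthalen‑1‑yl]butanal dimethyl acetal | COc1cccc2c(OCc3ccccc3)ccc([C@@H](c3cc(OCc4ccccc4)ccc3OCc3ccccc3)CCC(OC)OC)c12 | intermediate (not isolated)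
15 | (4S)‑4‑[2,5‑bis(benzyloxy)phenyl]‑4‑[4‑(benzyloxy)‑8‑methoxynaphthalen‑1‑yl]butanal | COc1cccc2c(OCc3ccccc3)ccc([C@@H](c3cc(OCc4ccccc4)ccc3OCc3ccccc3)CCC=O)c12 | intermediate
16 | (4S)‑4‑[2,5‑bis(benzyloxy)phenyl]‑4‑[4‑(benzyloxy)‑8‑methoxynaphthalen‑1‑yl]butanoic acid | COc1cccc2c(OCc3ccccc3)ccc([C@@H](c3cc(OCc4ccccc4)ccc3OCc3ccccc3)CCC(=O)O)c12 | intermediate
17 | mixed anhydride of 16 with trifluoroacetic acid | COc1cccc2c(OCc3ccccc3)ccc([C@@H](c3cc(OCc4ccccc4)ccc3OCc3ccccc3)CCC(=O)OC(=O)C(F)(F)F)c12 | intermediate (not isolated)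
18 | (4S)‑5,8‑bis(benzyloxy)‑4‑[4‑(benzyloxy)‑8‑methoxynaphthalen‑1‑yl]‑3,4‑dihydronaphthalen‑1(2H)‑one | COc1cccc2c(OCc3ccccc3)ccc([C@@H]3CCC(=O)c4c(OCc5ccccc5)ccc(OCc5ccccc5)c43)c12 | intermediate
19 | (4S)‑5,8‑dihydroxy‑4‑(4‑hydroxy‑8‑methoxynaphthalen‑1‑yl)‑3,4‑dihydronaphthalen‑1(2H)‑one | COc1cccc2c(O)ccc([C@@H]3CCC(=O)c4c(O)ccc(O)c43)c12 | target

**Totals**
Total steps: 10. Longest linear sequence: 8 (steps 1, 2, 3, 6, 7, 8, 9, 10 from compound 1); steps 4 and 5 make the boronic acid branch.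

**Three steps most likely to fail, with fallbacks**

Step 6 (Rh addition). The diarylmethine is flanked by a peri‑methoxy group and an ortho‑benzyloxy group, so both rate and ee are unproven for this pair. The fallback is an auxiliary‑controlled cuprate addition that sets out from 4 and 8 and comes back at 15.
- Horner–Wadsworth–Emmons reaction of 4 with diethyl {2‑oxo‑2‑[(4S)‑2‑oxo‑4‑phenyl‑1,3‑oxazolidin‑3‑yl]ethyl}phosphonate (LiCl, iPr2NEt, MeCN) gives the N‑enoyl oxazolidinone F1.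
- Bromide 8 with Mg in THF gives the aryl Grignard reagent F2.
- F2 with CuBr·SMe2 at −40 °C adds to the chelated s‑cis imide anti to the auxiliary phenyl group and gives the (3S) adduct F3.
- LiBH4 (THF/MeOH) releases the auxiliary and gives the alcohol F4.
- Dess–Martin periodinane gives the aldehyde F5.
- Ph3P=CHOMe gives the enol ether F6.
- 2 M HCl/THF hydrolyses F6 to 15, which re‑enters at step 8.

Step 7 (Wolff–Kishner). Hot KOH at 195 °C may nick the aryl ethers or leave the hindered hydrazone unreduced. The fallback is a radical deoxygenation that sets out from 12 and comes back at 14.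
- NaBH4 (MeOH, 0 °C) gives the alcohol F7 as a C2 epimer mixture.
- 1,1′‑Thiocarbonyldiimidazole (DMAP, ClCH2CH2Cl, reflux) gives the imidazolyl thiocarbamate F8.
- Bu3SnH/AIBN (toluene, 90 °C; Barton–McCombie) gives 14, which is hydrolysed to 15 as in the second stage of step 7.

Step 9 (Friedel–Crafts). Acid may attack the naphthalene ring or remove benzyl groups before ring closure. The fallback is an amide‑activation cyclisation that sets out from 16 and comes back at 18.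
- Me2NH·HCl, EDC·HCl, HOBt and iPr2NEt give the dimethylamide F9.
- Tf2O/2‑chloropyridine (CH2Cl2, −78 → 0 °C) generates a keteniminium/iminium electrophile that closes to the cyclic iminium triflate F10.
- Aqueous NaHCO3/THF hydrolyses F10 to 18.

**Further compounds**
F1 | step 6 | (4S)‑3‑{(2E)‑3‑[4‑(benzyloxy)‑8‑methoxynaphthalen‑1‑yl]prop‑2‑enoyl}‑4‑phenyl‑1,3‑oxazolidin‑2‑one | COc1cccc2c(OCc3ccccc3)ccc(/C=C/C(=O)N3C(=O)OC[C@@H]3c3ccccc3)c12
F2 | step 6 | [2,5‑bis(benzyloxy)phenyl]magnesium bromide | Br[Mg]c1cc(OCc2ccccc2)ccc1OCc1ccccc1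
F3 | step 6 | (4S)‑3‑{(3S)‑3‑[2,5‑bis(benzyloxy)phenyl]‑3‑[4‑(benzyloxy)‑8‑methoxynaphthalen‑1‑yl]propanoyl}‑4‑phenyl‑1,3‑oxazolidin‑2‑one | COc1cccc2c(OCc3ccccc3)ccc([C@@H](c3cc(OCc4ccccc4)ccc3OCc3ccccc3)CC(=O)N3C(=O)OC[C@@H]3c3ccccc3)c12
F4 | step 6 | (3S)‑3‑[2,5‑bis(benzyloxy)phenyl]‑3‑[4‑(benzyloxy)‑8‑methoxynaphthalen‑1‑yl]propan‑1‑ol | COc1cccc2c(OCc3ccccc3)ccc([C@@H](c3cc(OCc4ccccc4)ccc3OCc3ccccc3)CCO)c12
F5 | step 6 | (3S)‑3‑[2,5‑bis(benzyloxy)phenyl]‑3‑[4‑(benzyloxy)‑8‑methoxynaphthalen‑1‑yl]propanal | COc1cccc2c(OCc3ccccc3)ccc([C@@H](c3cc(OCc4ccccc4)ccc3OCc3ccccc3)CC=O)c12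
F6 | step 6 | 1‑(benzyloxy)‑4‑{(1S)‑1‑[2,5‑bis(benzyloxy)phenyl]‑4‑methoxybut‑3‑en‑1‑yl}‑5‑methoxynaphthalene (E/Z mixture) | COc1cccc2c(OCc3ccccc3)ccc([C@@H](c3cc(OCc4ccccc4)ccc3OCc3ccccc3)CC=COC)c12
F7 | step 7 | (4S)‑4‑[2,5‑bis(benzyloxy)phenyl]‑4‑[4‑(benzyloxy)‑8‑methoxynaphthalen‑1‑yl]‑1,1‑dimethoxybutan‑2‑ol (C2 epimers) | COc1cccc2c(OCc3ccccc3)ccc([C@@H](c3cc(OCc4ccccc4)ccc3OCc3ccccc3)CC(O)C(OC)OC)c12
F8 | step 7 | O‑{(4S)‑4‑[2,5‑bis(benzyloxy)phenyl]‑4‑[4‑(benzyloxy)‑8‑methoxynaphthalen‑1‑yl]‑1,1‑dimethoxybutan‑2‑yl} 1H‑imidazole‑1‑carbothioate | COc1cccc2c(OCc3ccccc3)ccc([C@@H](c3cc(OCc4ccccc4)ccc3OCc3ccccc3)CC(OC(=S)n3ccnc3)C(OC)OC)c12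
F9 | step 9 | (4S)‑4‑[2,5‑bis(benzyloxy)phenyl]‑4‑[4‑(benzyloxy)‑8‑methoxynaphthalen‑1‑yl]‑N,N‑dimethylbutanamide | COc1cccc2c(OCc3ccccc3)ccc([C@@H](c3cc(OCc4ccccc4)ccc3OCc3ccccc3)CCC(=O)N(C)C)c12
F10 | step 9 | N‑{(4S)‑5,8‑bis(benzyloxy)‑4‑[4‑(benzyloxy)‑8‑methoxynaphthalen‑1‑yl]‑3,4‑dihydronaphthalen‑1(2H)‑ylidene}‑N‑methylmethanaminium triflate | COc1cccc2c(OCc3ccccc3)ccc([C@@H]3CCC(=[N+](C)C)c4c(OCc5ccccc5)ccc(OCc5ccccc5)c43)c12.[O-]S(=O)(=O)C(F)(F)F
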